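**Assumptions**
- The target SMILES shows one keto–enol tautomer. The two enol forms interconvert rapidly, so making the curcuminoid 1,3-diketone makes the target.
- CIP analysis of the terpene ring gives C–OAr = S, C–OH = R, C–side chain = R and side-chain CH(CH3) = S. OH and OAr are cis to each other, and both are trans to the side chain.

## Retrosynthetic overview
1. The last C–C bond comes from a boron-templated (Pabon) aldol condensation of an O-terpenyl vanillin with feruloylacetone, giving the unsymmetrical curcuminoid.
2. The aryl ether C–O bond comes from Pd(0) cis-1,4 opening of a cyclohexadiene monoepoxide by vanillin. Double inversion places OAr cis to the liberated OH.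
3. The vinyl epoxide comes from a 4-alkylcyclohex-2-enone by nucleophilic epoxidation anti to the side chain, MeLi addition and dehydration.
4. The enone comes from (S)-citronellal and methyl vinyl ketone by an organocatalytic Michael addition followed by aldol condensation.
5. Ring order: the cyclohexenone is the only carbocycle built, then a transient oxirane that is opened in the etherification. Both arenes are purchased.

## Route

**Step 1**
Reactants: 1, (S)-(–)-citronellal; 2, methyl vinyl ketone
Product: 3, (2R,3S)-3,7-dimethyl-2-(3-oxobutyl)oct-6-enal
Conditions: 2 (1.5 equiv), (R)-2-[methoxy(diphenyl)methyl]pyrrolidine (5 mol %), ethyl 3,4-dihydroxybenzoate (20 mol %), neat, 4 °C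
Reagents that add atoms: methyl vinyl ketone (2), C=CC(C)=O
Why: This is an enamine-catalysed asymmetric Michael addition in which the (R)-diarylprolinol ether shields one face of the E-enamine, so C2 is set as R under catalyst control (about 9:1 dr or better) while C3 (S) comes unchanged from the chiral pool.

**Step 2**
Reactants: 3
Product: 4, (4R)-4-[(2S)-6-methylhept-5-en-2-yl]cyclohex-2-en-1-one
Conditions: 0.1 M aq KOH, n-Bu4NOH (cat.), Et2O/THF, reflux
Reagents that add atoms: none
Why: In this intramolecular aldol condensation the methyl-ketone enolate closes the only feasible six-membered ring onto the aldehyde and E1cB loss of water gives the enone, with the now γ stereocentre surviving the dilute phase-transfer base.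

**Step 3**
Reactants: 4
Product: 5, (1R,5R,6R)-5-[(2S)-6-methylhept-5-en-2-yl]-7-oxabicyclo[4.1.0]heptan-2-one, with the epoxide trans to the side chain
Conditions: 30% aq H2O2 (3 equiv), NaOH (0.3 equiv), MeOH, 0 °C
Reagents that add atoms: hydrogen peroxide, OO
Why: Weitz–Scheffer nucleophilic epoxidation attacks only the electron-poor enone C=C, leaving the prenyl-type alkene untouched, and HOO⁻ adds to C3 anti to the adjacent sec-alkyl group, which sets the future carbinol carbon (R).

**Step 4**
Reactants: 5
Product: 6, (1R,5R,6R)-2-methyl-5-[(2S)-6-methylhept-5-en-2-yl]-7-oxabicyclo[4.1.0]heptan-2-ol, as C-2 epimers with OH cis to the epoxide expected as the major one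
Conditions: MeLi (1.2 equiv), Et2O, –78 °C; aq NH4Cl
Reagents that add atoms: methyllithium, [Li]C
Why: 1,2-Addition of the organolithium to the ketone is much faster than epoxide opening at –78 °C, and the new carbinol centre is destroyed in the next step.

**Step 5**
Reactants: 6
Product: 7, (1S,5R,6R)-2-methyl-5-[(2S)-6-methylhept-5-en-2-yl]-7-oxabicyclo[4.1.0]hept-2-ene (vinyl epoxide)
Conditions: Burgess reagent (1.2 equiv), PhMe, 50 °C; Et3N-deactivated SiO2
Reagents that add atoms: none
Why: In this Burgess syn-elimination (Ei) the oxirane CH cannot eliminate, six-centre Ei eliminations of 1-methylcyclohexyl systems favour the endocyclic trisubstituted alkene (about 3:1, exocyclic isomer separated), and the neutral halide-free medium spares the epoxide.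

**Step 6**
Reactants: 7; 8, vanillin
Product: 9, 4-{[(1S,4R,5R)-4-hydroxy-2-methyl-5-[(2S)-6-methylhept-5-en-2-yl]cyclohex-2-en-1-yl]oxy}-3-methoxybenzaldehyde
Conditions: 8 (1.2 equiv), Pd(PPh3)4 (5 mol %), THF, 0 °C to rt
Reagents that add atoms: vanillin (8), COc1cc(C=O)ccc1O
Why: In this Tsuji–Trost opening of a cyclic vinyl epoxide, Pd(0) ionises the allylic C–O bond anti, the alkoxide deprotonates vanillin, and the phenoxide attacks the distal, less hindered allyl terminus anti to Pd, so double inversion sets C–OAr (S) cis-1,4 to the retained C–OH (R).

**Step 7**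
Reactants: 8, vanillin; 10, acetylacetone
Product: 11, feruloylacetone, (5E)-6-(4-hydroxy-3-methoxyphenyl)hex-5-ene-2,4-dione
Conditions: 10 (4 equiv), B2O3, EtOAc, 80 °C; then 8, B(On-Bu)3, n-BuNH2 (cat.); 0.4 M HCl, 50 °C
Reagents that add atoms: acetylacetone (10), CC(=O)CC(C)=O
Why: In this Pabon condensation the boron chelate blocks the central CH2 so the terminal CH3 condenses with the aldehyde, excess diketone stops the reaction at the mono-adduct, and E1cB dehydration gives the E-alkene.

**Step 8**
Reactants: 9; 11
Product: 12, Terpecurcumin B
Conditions: 11 (1.2 equiv), B2O3 (0.7 equiv), EtOAc, 70 °C, 30 min; then 9, B(On-Bu)3 (3 equiv), n-BuNH2 (0.4 equiv), 60 °C; then 0.4 M aq HCl, rt, 30 min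
Reagents that add atoms: none beyond 9 and 11
Why: In this second Pabon aldol condensation the remaining CH3 of the boron-chelated diketone condenses with aldehyde 9 to give the E-enone, no stereocentre is touched, transient borates of the free OH and phenol hydrolyse on work-up, and the brief cold dilute acid spares the allylic ether and alcohol.

## Compound list
| No. | Name | SMILES | Role |
|---|---|---|---|
| 1 | (S)-citronellal | `O=CC[C@@H](C)CCC=C(C)C` | starting material |
| 2 | methyl vinyl ketone | `C=CC(C)=O` | starting material |
| 3 | (2R,3S)-3,7-dimethyl-2-(3-oxobutyl)oct-6-enal | `CC(=O)CC[C@H]([C@@H](C)CCC=C(C)C)C=O` | intermediate |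
| 4 | (4R)-4-[(2S)-6-methylhept-5-en-2-yl]cyclohex-2-enone | `O=C1CC[C@H]([C@@H](C)CCC=C(C)C)C=C1` | intermediate |
| 5 | (1R,5R,6R)-epoxy ketone | `O=C1CC[C@H]([C@@H](C)CCC=C(C)C)[C@H]2O[C@H]21` | intermediate |
| 6 | (1R,5R,6R)-epoxy tertiary alcohol (C-2 epimers) | `CC1(O)CC[C@H]([C@@H](C)CCC=C(C)C)[C@H]2O[C@H]21` | intermediate |
| 7 | (1S,5R,6R)-vinyl epoxide | `CC1=CC[C@H]([C@@H](C)CCC=C(C)C)[C@H]2O[C@H]21` | intermediate |
| 8 | vanillin | `COc1cc(C=O)ccc1O` | starting material |
| 9 | O-terpenyl vanillin (1S,4R,5R,2'S) | `COc1cc(C=O)ccc1O[C@H]1C[C@H]([C@@H](C)CCC=C(C)C)[C@@H](O)C=C1C` | intermediate |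
| 10 | acetylacetone | `CC(=O)CC(C)=O` | starting material |
| 11 | feruloylacetone | `COc1cc(/C=C/C(=O)CC(C)=O)ccc1O` | intermediate |
| 12 | Terpecurcumin B | `COc1cc(/C=C/C(=O)/C=C(O)/C=C/c2ccc(O[C@H]3C[C@H]([C@@H](C)CCC=C(C)C)[C@@H](O)C=C3C)c(OC)c2)ccc1O` | target |

## Summary
- **Total steps:** 8
- **Longest linear sequence:** 7 (steps 1–6, then 8)

**Steps most likely to fail**

1. **Step 5.** The endo/exo regiochemistry of the dehydration is uncertain and the vinyl epoxide is labile.
   - Fallback: abandon the vinyl epoxide.
   - Convert 4 with LDA/PhNTf2 to the cross-conjugated dienyl triflate, then use MeMgBr/Fe(acac)3 to reach (–)-zingiberene.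
   - A ¹O2 [4+2] cycloaddition anti to the side chain followed by Et3N-mediated Kornblum–DeLaMare rearrangement gives the 4-hydroxy-2-methyl-5-alkylcyclohexenone.
   - TBS protection and Luche reduction give the alcohol cis to the side chain. Mitsunobu inversion with vanillin and desilylation then give 9.

2. **Step 6.** Risks are 1,2- versus 1,4-attack, reversible ionisation of the electron-poor aryl ether, and β-H elimination leading to aromatisation.
   - Fallback: form the aryl ether by SNAr with retention at carbon instead of by attack of a phenoxide on the π-allyl.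
   - Treat 7 with Pd(0)/AcOH to obtain the cis-1,4-hydroxy acetate, protect the free OH as its TBS ether, and cleave the acetate with K2CO3/MeOH.
   - React the alkoxide (KHMDS) with 4-fluoro-3-methoxybenzaldehyde, then remove the TBS group to give 9.

3. **Step 8.** Risks are modest yield, scrambling to symmetrical curcumin, and acid sensitivity of the allylic ether during boron removal.
   - Fallback: move the etherification to the end.
   - Mask commercial curcumin as its BF2 chelate with BF3·OEt2. This removes the diketone as a carbon nucleophile.
   - Couple an excess of the chelate with 7 under Pd(0) to obtain the mono-ether.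
   - Release the diketone with aqueous MeOH/sodium oxalate at near-neutral pH.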